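**Strategy.** The hydroxyquinone ring (numbered C1=O, C2–OH, C3–prenyl, C4=O, C5–chromanyl, C6–H) is cut at C6–C1 and C3–C4 into two three-carbon pieces. C4–C5–C6 is an acrylate carried on position 3 of a preformed (3R)-chroman. C1–C2–C3 with its prenyl group is 6-methylhept-5-en-2-one, whose methyl carbon (C1) bears a phenylsulfinyl group. A one-pot Michael–Claisen [3+3] annulation joins both bonds, and sulfoxide elimination aromatizes the new ring to the 2-prenylresorcinol. This exploits the 1,3-dioxygen pattern at C2 and C4 flanking C3, a latent 2-alkylcyclohexane-1,3-dione. Oxidation at C1 then gives the quinone. The stereocentre comes from asymmetric hydrogenation of a Stobbe half-ester.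

Key step: step 12

Remark on the chemistry: the quinone is treated as the 2-hydroxy-1,4-dione tautomer drawn; its 4-hydroxy-1,2-dione form is the same compound. Abbreviations: prenyl = 3-methylbut-2-en-1-yl, MOM = methoxymethyl.

**Route**

Step 1
Reactants: 1 2,4,6-trihydroxybenzaldehyde; 2 1-bromo-3-methylbut-2-ene (prenyl bromide)
Product: 3 2,4,6-trihydroxy-3-prenylbenzaldehyde
Conditions: DBU (1.0 equiv), THF, 0 °C to 20 °C
Reagents that add atoms: none
Why: Base-mediated C-alkylation (C-prenylation) of the phloroglucinol-type phenoxide at a ring carbon; the two free ring positions are equivalent, so only one mono-prenyl isomer can form.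

Step 2
Reactants: 3 2,4,6-trihydroxy-3-prenylbenzaldehyde
Product: 4 2-hydroxy-4,6-bis(methoxymethoxy)-3-prenylbenzaldehyde
Conditions: MOMCl (2.2 equiv), iPr2NEt (3 equiv), CH2Cl2, 0 °C
Reagents that add atoms: chloromethyl methyl ether (MOMCl) COCCl
Why: O-Alkylation (MOM protection) should occur first at the acidic 4-hydroxyl and then at the less hindered of the two chelated ortho-hydroxyls, so the hydroxyl flanked by the formyl and prenyl groups should remain free.

Step 3
Reactants: 4 2-hydroxy-4,6-bis(methoxymethoxy)-3-prenylbenzaldehyde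
Product: 5 2-methoxy-4,6-bis(methoxymethoxy)-3-prenylbenzaldehyde
Conditions: MeI (3 equiv), K2CO3 (3 equiv), DMF, 40 °C
Reagents that add atoms: iodomethane CI
Why: Williamson ether synthesis at the one remaining phenol fixes the methoxy group next to the prenyl group.

Step 4
Reactants: 5 2-methoxy-4,6-bis(methoxymethoxy)-3-prenylbenzaldehyde; 6 dimethyl succinate
Product: 7 (E)-3-(methoxycarbonyl)-4-[2-methoxy-4,6-bis(methoxymethoxy)-3-prenylphenyl]but-3-enoic acid
Conditions: NaOMe (2.5 equiv), MeOH, reflux; then cold 1 M HCl to pH 3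
Reagents that add atoms: none
Why: Stobbe condensation, in which aldol addition, paraconate lactone formation and E1cB ring opening should give the (E)-arylidene succinic half-ester with the free acid on the CH2 arm.

Step 5
Reactants: 7 (E)-3-(methoxycarbonyl)-4-[2-methoxy-4,6-bis(methoxymethoxy)-3-prenylphenyl]but-3-enoic acid
Product: 8 (3R)-3-(methoxycarbonyl)-4-[2-methoxy-4,6-bis(methoxymethoxy)-3-prenylphenyl]butanoic acid
Conditions: H2 (6 bar), [Rh(cod)((S,S)-Et-DuPhos)]OTf (1 mol %), NaOMe (0.1 equiv), MeOH, 25 °C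
Reagents that add atoms: none
Why: Carboxylate-directed asymmetric hydrogenation of an itaconate-type half-ester sets the stereocentre by delivery of H2 to one face of the chelated alkene; the (S,S)-ligand is expected by analogy with other β-aryl Stobbe half-esters to give the (R)-acid (the (R,R)-ligand would be used if the sense proved opposite), and the isolated prenyl alkene should not bind this catalyst.

Step 6
Reactants: 8 (3R)-3-(methoxycarbonyl)-4-[2-methoxy-4,6-bis(methoxymethoxy)-3-prenylphenyl]butanoic acid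
Product: 11 (4R)-4-[(2,4-dihydroxy-6-methoxy-5-prenylphenyl)methyl]oxolan-2-one, via hydroxy acid 9 (not isolated), via bis-MOM lactone 10 (not isolated)
Conditions: LiOH·H2O (1.0 equiv), THF–MeOH, then evaporate; LiBH4 (2.5 equiv), THF, 0 °C to 20 °C; then 3 M HCl, MeOH, 40 °C
Reagents that add atoms: none
Why: LiBH4 reduces the methyl ester but not the lithium carboxylate (chemoselective hydride reduction), and the acidic methanol then closes the γ-lactone and cleaves both MOM acetals, with the stereocentre untouched.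

Step 7
Reactants: 11 (4R)-4-[(2,4-dihydroxy-6-methoxy-5-prenylphenyl)methyl]oxolan-2-one
Product: 12 2-[(3R)-7-hydroxy-5-methoxy-6-prenyl-3,4-dihydro-2H-chromen-3-yl]acetic acid
Conditions: Cs2CO3 (3 equiv), DMF, 100 °C; then 1 M HCl
Reagents that add atoms: none
Why: Intramolecular Williamson-type alkylation in which the ortho-phenoxide attacks the lactone O–CH2 carbon (alkyl–oxygen fission, 6-exo-tet) and the carboxylate leaving group makes the ring switch irreversible, whereas attack at the carbonyl is reversible and the second phenoxide cannot reach.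

Step 8
Reactants: 12 2-[(3R)-7-hydroxy-5-methoxy-6-prenyl-3,4-dihydro-2H-chromen-3-yl]acetic acid
Product: 13 methyl 2-[(3R)-7-hydroxy-5-methoxy-6-prenyl-3,4-dihydro-2H-chromen-3-yl]acetate
Conditions: Me3SiCHN2 (1.2 equiv), toluene–MeOH 4:1, 0 °C
Reagents that add atoms: (trimethylsilyl)diazomethane C[Si](C)(C)C=[N+]=[N-]
Why: Methyl esterification with a diazomethane surrogate, in which only the carboxylic acid is acidic enough to protonate the diazo carbon, so the phenol should stay free.

Step 9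
Reactants: 13 methyl 2-[(3R)-7-hydroxy-5-methoxy-6-prenyl-3,4-dihydro-2H-chromen-3-yl]acetate
Product: 14 methyl 2-[(3R)-5-methoxy-7-(methoxymethoxy)-6-prenyl-3,4-dihydro-2H-chromen-3-yl]acetate
Conditions: MOMCl (1.5 equiv), iPr2NEt (2 equiv), CH2Cl2, 0 °C to 20 °C
Reagents that add atoms: chloromethyl methyl ether (MOMCl) COCCl
Why: MOM protection (O-alkylation) masks the ring A phenol against the bases of steps 10 and 12 and against the oxidant of step 13.

Step 10
Reactants: 14 methyl 2-[(3R)-5-methoxy-7-(methoxymethoxy)-6-prenyl-3,4-dihydro-2H-chromen-3-yl]acetate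
Product: 17 methyl 2-[(3R)-5-methoxy-7-(methoxymethoxy)-6-prenyl-3,4-dihydro-2H-chromen-3-yl]prop-2-enoate, via Mannich base 15 (not isolated), via ammonium iodide 16 (not isolated)
Conditions: LiN(iPr)2 (1.15 equiv), THF, −78 °C; [Me2N=CH2]I (1.5 equiv), −78 °C to 20 °C; then MeI (5 equiv), MeOH, 20 °C; then DBU (2 equiv), CH2Cl2, 20 °C
Reagents that add atoms: N,N-dimethylmethyleneiminium iodide (Eschenmoser's salt) C=[N+](C)C.[I-]
Why: Mannich reaction of the ester enolate with the iminium salt, quaternization and E1cB (Hofmann-type) elimination install the α-methylene group; the stereocentre is β to the ester and is not deprotonated.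

Step 11
Reactants: 18 6-methylhept-5-en-2-one
Product: 19 6-methyl-1-(phenylsulfinyl)hept-5-en-2-one (racemic at sulfur)
Conditions: LiN(iPr)2 (2.2 equiv), THF, −78 °C; PhS(O)OMe (1.1 equiv), −78 °C to 0 °C; then 1 M HCl
Reagents that add atoms: methyl benzenesulfinate COS(=O)c1ccccc1
Why: Kinetic deprotonation of the methyl ketone at CH3 and sulfinylation of the enolate (Claisen-type S-acylation) should give the β-keto sulfoxide, whose deprotonation by the second equivalent of base prevents a second reaction.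

Step 12
Reactants: 17 methyl 2-[(3R)-5-methoxy-7-(methoxymethoxy)-6-prenyl-3,4-dihydro-2H-chromen-3-yl]prop-2-enoate; 19 6-methyl-1-(phenylsulfinyl)hept-5-en-2-one (1.2 equiv)
Product: 22 4-[(3R)-5-methoxy-7-(methoxymethoxy)-6-prenyl-3,4-dihydro-2H-chromen-3-yl]-2-prenylbenzene-1,3-diol, via Michael adduct 20 (not isolated), via sulfinyl dione 21 (not isolated)
Conditions: t-BuOK (0.2 equiv), THF, 20 °C; then t-BuOK (2.8 equiv), 0 °C to 20 °C; then AcOH (3 equiv), 65 °C
Reagents that add atoms: none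
Why: The sulfinyl-stabilized enolate of 19 (its C1–H is by far the most acidic) adds to the acrylate CH2 of 17 (Michael addition, bond C6–C1 of the new ring) while only catalytic base is present; with excess t-BuOK the small equilibrium share of the C3 enolate of keto ester 20 then attacks the ester carbonyl (Claisen/Dieckmann-type condensation, bond C3–C4), and the resulting 2-alkylcyclohexane-1,3-dione enolate is the thermodynamic sink, as in the classical Michael–Claisen synthesis of dihydroresorcinols from β-dicarbonyl donors and acrylates. The single ring closes in a 6-(enolendo)-exo-trig mode. After neutralization, thermal syn-elimination of benzenesulfenic acid from the α-sulfinyl ketone (only C6 offers β-hydrogens) places the C6=C1 double bond, and enolization aromatizes the ring to the resorcinol without any external oxidant, which spares both prenyl groups. No new stereocentre survives: those formed transiently at C1, C5 and sulfur are destroyed on aromatization, and chroman C-3 should keep its configuration because, while the acrylate is present, no base stronger than the β-keto sulfoxide enolate is in the flask. The step needs regiocontrol (which α-carbon of the ketone forms which bond) and C- over O-acylation; the sulfinyl group secures the first, and the reversibility of O-acylation together with the stability of the β-diketonate secures the second.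

Step 13
Reactants: 22 4-[(3R)-5-methoxy-7-(methoxymethoxy)-6-prenyl-3,4-dihydro-2H-chromen-3-yl]-2-prenylbenzene-1,3-diol
Product: 23 2-hydroxy-5-[(3R)-5-methoxy-7-(methoxymethoxy)-6-prenyl-3,4-dihydro-2H-chromen-3-yl]-3-prenylcyclohexa-2,5-diene-1,4-dione
Conditions: K2[ON(SO3)2] (Fremy's salt, 2.5 equiv), KH2PO4 (aq., pH 6), acetone–H2O, 0 °C to 20 °C
Reagents that add atoms: potassium nitrosodisulfonate (Fremy's salt) [O]N(S(=O)(=O)[O-])S(=O)(=O)[O-].[K+].[K+]
Why: Teuber oxidation, in which the phenoxyl radical of the resorcinol is trapped by a second nitrosodisulfonate radical at C1, the only free position ortho or para to a hydroxyl, and loss of imidodisulfonate gives the 2-hydroxy-1,4-quinone; the ring A oxygen atoms are all etherified and should be inert.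

Step 14
Reactants: 23 2-hydroxy-5-[(3R)-5-methoxy-7-(methoxymethoxy)-6-prenyl-3,4-dihydro-2H-chromen-3-yl]-3-prenylcyclohexa-2,5-diene-1,4-dione
Product: 24 2-hydroxy-5-[(3R)-7-hydroxy-5-methoxy-6-prenyl-3,4-dihydro-2H-chromen-3-yl]-3-prenylcyclohexa-2,5-diene-1,4-dione (target)
Conditions: p-TsOH·H2O (0.2 equiv), MeOH, 35 °C
Reagents that add atoms: none
Why: Acid-catalysed transacetalization removes the MOM group under conditions mild enough that neither prenyl group should cyclize onto its neighbouring hydroxyl.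

**Compound list**

1 | 2,4,6-trihydroxybenzaldehyde | O=Cc1c(O)cc(O)cc1O | starting material
2 | 1-bromo-3-methylbut-2-ene (prenyl bromide) | CC(C)=CCBr | starting material
3 | 2,4,6-trihydroxy-3-prenylbenzaldehyde | O=Cc1c(O)cc(O)c(CC=C(C)C)c1O | intermediate
4 | 2-hydroxy-4,6-bis(methoxymethoxy)-3-prenylbenzaldehyde | O=Cc1c(OCOC)cc(OCOC)c(CC=C(C)C)c1O | intermediate
5 | 2-methoxy-4,6-bis(methoxymethoxy)-3-prenylbenzaldehyde | COc1c(CC=C(C)C)c(OCOC)cc(OCOC)c1C=O | intermediate
6 | dimethyl succinate | COC(=O)CCC(=O)OC | starting material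
7 | (E)-3-(methoxycarbonyl)-4-[2-methoxy-4,6-bis(methoxymethoxy)-3-prenylphenyl]but-3-enoic acid | COc1c(CC=C(C)C)c(OCOC)cc(OCOC)c1/C=C(\CC(=O)O)C(=O)OC | intermediate
8 | (3R)-3-(methoxycarbonyl)-4-[2-methoxy-4,6-bis(methoxymethoxy)-3-prenylphenyl]butanoic acid | COc1c(CC=C(C)C)c(OCOC)cc(OCOC)c1C[C@H](CC(=O)O)C(=O)OC | intermediate
9 | (3R)-3-(hydroxymethyl)-4-[2-methoxy-4,6-bis(methoxymethoxy)-3-prenylphenyl]butanoic acid | COc1c(CC=C(C)C)c(OCOC)cc(OCOC)c1C[C@H](CC(=O)O)CO | intermediate
10 | (4R)-4-{[2-methoxy-4,6-bis(methoxymethoxy)-3-prenylphenyl]methyl}oxolan-2-one | COc1c(CC=C(C)C)c(OCOC)cc(OCOC)c1C[C@@H]1CC(=O)OC1 | intermediate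
11 | (4R)-4-[(2,4-dihydroxy-6-methoxy-5-prenylphenyl)methyl]oxolan-2-one | COc1c(CC=C(C)C)c(O)cc(O)c1C[C@@H]1CC(=O)OC1 | intermediate
12 | 2-[(3R)-7-hydroxy-5-methoxy-6-prenyl-3,4-dihydro-2H-chromen-3-yl]acetic acid | COc1c(CC=C(C)C)c(O)cc2c1C[C@H](CC(=O)O)CO2 | intermediate
13 | methyl 2-[(3R)-7-hydroxy-5-methoxy-6-prenyl-3,4-dihydro-2H-chromen-3-yl]acetate | COc1c(CC=C(C)C)c(O)cc2c1C[C@H](CC(=O)OC)CO2 | intermediate
14 | methyl 2-[(3R)-5-methoxy-7-(methoxymethoxy)-6-prenyl-3,4-dihydro-2H-chromen-3-yl]acetate | COc1c(CC=C(C)C)c(OCOC)cc2c1C[C@H](CC(=O)OC)CO2 | intermediate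
15 | methyl 3-(dimethylamino)-2-[(3R)-5-methoxy-7-(methoxymethoxy)-6-prenyl-3,4-dihydro-2H-chromen-3-yl]propanoate (both C-2 epimers) | COc1c(CC=C(C)C)c(OCOC)cc2c1C[C@H](C(CN(C)C)C(=O)OC)CO2 | intermediate
16 | 3-methoxy-2-[(3R)-5-methoxy-7-(methoxymethoxy)-6-prenyl-3,4-dihydro-2H-chromen-3-yl]-N,N,N-trimethyl-3-oxopropan-1-aminium iodide | COc1c(CC=C(C)C)c(OCOC)cc2c1C[C@H](C(C[N+](C)(C)C)C(=O)OC)CO2.[I-] | intermediate
17 | methyl 2-[(3R)-5-methoxy-7-(methoxymethoxy)-6-prenyl-3,4-dihydro-2H-chromen-3-yl]prop-2-enoate | COc1c(CC=C(C)C)c(OCOC)cc2c1C[C@H](C(=C)C(=O)OC)CO2 | intermediate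
18 | 6-methylhept-5-en-2-one | CC(C)=CCCC(C)=O | starting material
19 | 6-methyl-1-(phenylsulfinyl)hept-5-en-2-one (racemic at sulfur) | CC(C)=CCCC(=O)CS(=O)c1ccccc1 | intermediate
20 | methyl 2-[(3R)-5-methoxy-7-(methoxymethoxy)-6-prenyl-3,4-dihydro-2H-chromen-3-yl]-9-methyl-5-oxo-4-(phenylsulfinyl)dec-8-enoate (diastereomer mixture) | COc1c(CC=C(C)C)c(OCOC)cc2c1C[C@H](C(CC(C(=O)CCC=C(C)C)S(=O)c1ccccc1)C(=O)OC)CO2 | intermediate
21 | 4-[(3R)-5-methoxy-7-(methoxymethoxy)-6-prenyl-3,4-dihydro-2H-chromen-3-yl]-2-prenyl-6-(phenylsulfinyl)cyclohexane-1,3-dione (diastereomer mixture) | COc1c(CC=C(C)C)c(OCOC)cc2c1C[C@H](C1CC(S(=O)c3ccccc3)C(=O)C(CC=C(C)C)C1=O)CO2 | intermediate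
22 | 4-[(3R)-5-methoxy-7-(methoxymethoxy)-6-prenyl-3,4-dihydro-2H-chromen-3-yl]-2-prenylbenzene-1,3-diol | COc1c(CC=C(C)C)c(OCOC)cc2c1C[C@H](c1ccc(O)c(CC=C(C)C)c1O)CO2 | intermediate
23 | 2-hydroxy-5-[(3R)-5-methoxy-7-(methoxymethoxy)-6-prenyl-3,4-dihydro-2H-chromen-3-yl]-3-prenylcyclohexa-2,5-diene-1,4-dione | COc1c(CC=C(C)C)c(OCOC)cc2c1C[C@H](C1=CC(=O)C(O)=C(CC=C(C)C)C1=O)CO2 | intermediate
24 | 2-hydroxy-5-[(3R)-7-hydroxy-5-methoxy-6-prenyl-3,4-dihydro-2H-chromen-3-yl]-3-prenylcyclohexa-2,5-diene-1,4-dione | COc1c(CC=C(C)C)c(O)cc2c1C[C@H](C1=CC(=O)C(O)=C(CC=C(C)C)C1=O)CO2 | target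

**Step count**

Total steps: 14. Longest linear sequence: 13 (steps 1 to 10 and 12 to 14); step 11 is a one-step side branch.

**Steps most likely to fail**

Step 12. The conjugate addition to the α-branched acrylate may be slow and may reverse under the strongly basic ring-closure conditions, and sulfenic acid may be lost before the ring has closed, which would divert material to open-chain enones. The fallback sets out from 17 and 18 and returns at 22; it builds the ring stepwise with sulfur at the sulfide level and raises it to the sulfoxide only after ring closure. Ketone 18 would be sulfenylated at the methyl group (LiN(iPr)2, PhSSPh, THF, −78 °C) to 6-methyl-1-(phenylsulfanyl)hept-5-en-2-one F1. Conjugate addition of F1 to 17 (catalytic t-BuOK, THF) should give methyl 2-[(3R)-5-methoxy-7-(methoxymethoxy)-6-prenyl-3,4-dihydro-2H-chromen-3-yl]-9-methyl-5-oxo-4-(phenylsulfanyl)dec-8-enoate F2, which is isolated. Claisen cyclization (t-BuOK, THF) should then give 4-[(3R)-5-methoxy-7-(methoxymethoxy)-6-prenyl-3,4-dihydro-2H-chromen-3-yl]-2-prenyl-6-(phenylsulfanyl)cyclohexane-1,3-dione F3. Selective S-oxidation (H2O2, (CF3)2CHOH, 20 °C) should give 21, and heating in toluene at 80 °C should give 22.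

Step 7. Alkyl–oxygen cleavage of a γ-lactone by a phenoxide is slow, so reversible attack at the carbonyl and thermal decomposition of the electron-rich prenylphenol may compete. The fallback sets out from 10 (isolated by stopping step 6 after a pH 4 work-up) and returns at 13. Lactone 10 would be opened with KOH in aqueous MeOH and the potassium salt alkylated with MeI in DMF to give methyl (3R)-3-(hydroxymethyl)-4-[2-methoxy-4,6-bis(methoxymethoxy)-3-prenylphenyl]butanoate F4. Mesylation (MsCl, Et3N, CH2Cl2, 0 °C) should give methyl (3R)-4-[2-methoxy-4,6-bis(methoxymethoxy)-3-prenylphenyl]-3-[(methylsulfonyloxy)methyl]butanoate F5. HCl in MeOH should remove both MOM groups to give methyl (3R)-4-(2,4-dihydroxy-6-methoxy-5-prenylphenyl)-3-[(methylsulfonyloxy)methyl]butanoate F6. K2CO3 in acetone should close the chroman by phenoxide displacement of the primary mesylate and give 13.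

Step 5. The two ortho substituents on the aryl group may hinder binding of the alkene to rhodium, so that turnover is slow and facial selectivity is eroded. The fallback sets out from 5 and returns at 11; it sets the stereocentre by auxiliary-controlled alkylation instead.
- Horner–Wadsworth–Emmons reaction of 5 with (4S)-4-benzyl-3-[(diethoxyphosphoryl)acetyl]-1,3-oxazolidin-2-one (LiCl, iPr2NEt, MeCN) should give (4S)-4-benzyl-3-{(2E)-3-[2-methoxy-4,6-bis(methoxymethoxy)-3-prenylphenyl]prop-2-enoyl}-1,3-oxazolidin-2-one F7.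
- Conjugate reduction with LiBH(s-Bu)3 (THF, −78 °C) should give (4S)-4-benzyl-3-{3-[2-methoxy-4,6-bis(methoxymethoxy)-3-prenylphenyl]propanoyl}-1,3-oxazolidin-2-one F8.
- Enolization with NaN(SiMe3)2 and alkylation with tert-butyl bromoacetate at −78 °C, anti to the benzyl group of the auxiliary, should give tert-butyl (3R)-4-[(4S)-4-benzyl-2-oxo-1,3-oxazolidin-3-yl]-3-{[2-methoxy-4,6-bis(methoxymethoxy)-3-prenylphenyl]methyl}-4-oxobutanoate F9.
- LiBH4 (THF, 0 °C) should release tert-butyl (3R)-3-(hydroxymethyl)-4-[2-methoxy-4,6-bis(methoxymethoxy)-3-prenylphenyl]butanoate F10.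
- HCl in MeOH at 40 °C should lactonize F10 and remove both MOM groups to give 11.

**Further compounds**

F1 | step 12 | 6-methyl-1-(phenylsulfanyl)hept-5-en-2-one | CC(C)=CCCC(=O)CSc1ccccc1
F2 | step 12 | methyl 2-[(3R)-5-methoxy-7-(methoxymethoxy)-6-prenyl-3,4-dihydro-2H-chromen-3-yl]-9-methyl-5-oxo-4-(phenylsulfanyl)dec-8-enoate | COc1c(CC=C(C)C)c(OCOC)cc2c1C[C@H](C(CC(C(=O)CCC=C(C)C)Sc1ccccc1)C(=O)OC)CO2
F3 | step 12 | 4-[(3R)-5-methoxy-7-(methoxymethoxy)-6-prenyl-3,4-dihydro-2H-chromen-3-yl]-2-prenyl-6-(phenylsulfanyl)cyclohexane-1,3-dione | COc1c(CC=C(C)C)c(OCOC)cc2c1C[C@H](C1CC(Sc3ccccc3)C(=O)C(CC=C(C)C)C1=O)CO2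
F4 | step 7 | methyl (3R)-3-(hydroxymethyl)-4-[2-methoxy-4,6-bis(methoxymethoxy)-3-prenylphenyl]butanoate | COc1c(CC=C(C)C)c(OCOC)cc(OCOC)c1C[C@H](CC(=O)OC)CO
F5 | step 7 | methyl (3R)-4-[2-methoxy-4,6-bis(methoxymethoxy)-3-prenylphenyl]-3-[(methylsulfonyloxy)methyl]butanoate | COc1c(CC=C(C)C)c(OCOC)cc(OCOC)c1C[C@H](CC(=O)OC)COS(C)(=O)=O
F6 | step 7 | methyl (3R)-4-(2,4-dihydroxy-6-methoxy-5-prenylphenyl)-3-[(methylsulfonyloxy)methyl]butanoate | COc1c(CC=C(C)C)c(O)cc(O)c1C[C@H](CC(=O)OC)COS(C)(=O)=O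
F7 | step 5 | (4S)-4-benzyl-3-{(2E)-3-[2-methoxy-4,6-bis(methoxymethoxy)-3-prenylphenyl]prop-2-enoyl}-1,3-oxazolidin-2-one | COc1c(CC=C(C)C)c(OCOC)cc(OCOC)c1/C=C/C(=O)N1[C@@H](Cc2ccccc2)COC1=O
F8 | step 5 | (4S)-4-benzyl-3-{3-[2-methoxy-4,6-bis(methoxymethoxy)-3-prenylphenyl]propanoyl}-1,3-oxazolidin-2-one | COc1c(CC=C(C)C)c(OCOC)cc(OCOC)c1CCC(=O)N1[C@@H](Cc2ccccc2)COC1=O
F9 | step 5 | tert-butyl (3R)-4-[(4S)-4-benzyl-2-oxo-1,3-oxazolidin-3-yl]-3-{[2-methoxy-4,6-bis(methoxymethoxy)-3-prenylphenyl]methyl}-4-oxobutanoate | COc1c(CC=C(C)C)c(OCOC)cc(OCOC)c1C[C@H](CC(=O)OC(C)(C)C)C(=O)N1[C@@H](Cc2ccccc2)COC1=O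
F10 | step 5 | tert-butyl (3R)-3-(hydroxymethyl)-4-[2-methoxy-4,6-bis(methoxymethoxy)-3-prenylphenyl]butanoate | COc1c(CC=C(C)C)c(OCOC)cc(OCOC)c1C[C@H](CC(=O)OC(C)(C)C)CO
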